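The route rests on cutting the C7–C8 bond of the glyceryl chain carried by the 4'-oxygen of ring B. The anti (erythro) pair made up of the C7 carbinol on ring D and the aryloxy-bearing C8, next to the C9 primary alcohol, is the reduced form of an anti 2-aryloxy-3-hydroxy aldehyde. An L-proline enamine cross-aldol between a flavone-bound aryloxyacetaldehyde and 4-formylphenyl pivalate therefore makes that bond and both stereocenters in one operation, and NaBH4 then fixes C9. The aldol donor is 5,7-di-O-benzyltricin with an OCH2CHO arm on O4', built by chalcone condensation and oxidative closure of ring C.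

Key step: step 7

Remark: C7 is the benzylic carbinol carbon on ring D, C8 the ether carbon, C9 the CH2OH carbon; rings A and C form the chromone, ring B is the dimethoxyphenyl ring; L-proline is assumed to induce the same facial sense with this donor as with simpler alpha-oxygenated aldehydes.

Step 1
Reactants: 1 2,4,6-trihydroxyacetophenone
Product: 2 4,6-bis(benzyloxy)-2-hydroxyacetophenone
Conditions: BnBr (2.1 equiv), K2CO3, acetone, reflux
Reagents that add atoms: benzyl bromide, BrCc1ccccc1
Why: Williamson etherification with a carbonate base alkylates the hydroxyl para to the acetyl group and one ortho hydroxyl, while the remaining ortho hydroxyl is locked in a hydrogen bond to the carbonyl oxygen and stays free when the bromide is limited to two equivalents.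

Step 2
Reactants: 3 syringaldehyde; 4 bromoacetaldehyde diethyl acetal
Product: 5 4-(2,2-diethoxyethoxy)-3,5-dimethoxybenzaldehyde
Conditions: Cs2CO3, DMF, 100 °C
Reagents that add atoms: none
Why: Williamson O-alkylation in which the cesium phenoxide of the hindered phenol displaces bromide from the primary carbon in a dipolar aprotic solvent, the non-enolisable aryl aldehyde and the acetal being inert to carbonate.

Step 3
Reactants: 2 4,6-bis(benzyloxy)-2-hydroxyacetophenone; 5 4-(2,2-diethoxyethoxy)-3,5-dimethoxybenzaldehyde
Product: 6 (E)-1-[2,4-bis(benzyloxy)-6-hydroxyphenyl]-3-[4-(2,2-diethoxyethoxy)-3,5-dimethoxyphenyl]prop-2-en-1-one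
Conditions: KOH (50% aq), EtOH–THF, rt; AcOH to pH 6
Reagents that add atoms: none
Why: Claisen–Schmidt condensation in which the methyl ketone enolate adds to the non-enolisable aldehyde and the aldol dehydrates by E1cB to the conjugated (E)-enone, benzyl ethers and the acetal being stable to hydroxide and to the weakly acidic quench.

Step 4
Reactants: 6 the 2'-hydroxychalcone
Product: 7 5,7-bis(benzyloxy)-2-[4-(2,2-diethoxyethoxy)-3,5-dimethoxyphenyl]-4H-chromen-4-one
Conditions: I2 (10 mol%), DMSO, 120 °C; Na2S2O3 (aq) work-up
Reagents that add atoms: none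
Why: Iodine-catalysed oxidative cyclisation of a 2'-hydroxychalcone, in which the phenol oxygen adds to the enone to close ring C (6-endo oxa-Michael), alpha-iodination and loss of HI install the C2–C3 double bond and DMSO reoxidises HI to I2; the acetal should survive because the beta-aryloxy oxygen retards its ionisation.

Step 5
Reactants: 7 the flavone diethyl acetal
Product: 8 {4-[5,7-bis(benzyloxy)-4-oxo-4H-chromen-2-yl]-2,6-dimethoxyphenoxy}acetaldehyde
Conditions: 2 M HCl (aq)–THF, 50 °C; dried azeotropically with toluene and used at once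
Reagents that add atoms: water, O
Why: Acid-catalysed acetal hydrolysis through the oxocarbenium ion, warm enough to overcome the retarding beta-aryloxy group yet too mild to cleave aryl benzyl ethers, with the hydrate-prone aldehyde carried forward without storage.

Step 6
Reactants: 9 4-hydroxybenzaldehyde
Product: 10 4-formylphenyl pivalate
Conditions: pivaloyl chloride, Et3N, DMAP (cat.), CH2Cl2, 0 °C to rt
Reagents that add atoms: pivaloyl chloride, CC(C)(C)C(=O)Cl
Why: O-acylation of the phenol by nucleophilic acyl substitution, giving a bulky electron-withdrawing ester that makes the formyl group more electrophilic and resists aminolysis by the amine catalyst of the next step.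

Step 7
Reactants: 8 the flavone-bound aryloxyacetaldehyde; 10 4-formylphenyl pivalate
Product: 12 4-[(1S,2R)-2-{4-[5,7-bis(benzyloxy)-4-oxo-4H-chromen-2-yl]-2,6-dimethoxyphenoxy}-1,3-dihydroxypropyl]phenyl pivalate, via anti aldol aldehyde 11 (not isolated)
Conditions: 10 (4 equiv), L-proline (30 mol%), DMF, 4 °C, 8 in DMF added by syringe pump over 24 h; then MeOH, NaBH4 (excess over all formyl groups), −20 °C; NH4Cl (aq)
Reagents that add atoms: none
Why: L-Proline condenses with 8, the only enolisable aldehyde, to the (E)-enamine, which attacks the Re face of the formyl group of 10 through a chair-like transition state in which the carboxylic acid of the catalyst hydrogen-bonds the acceptor oxygen and the aryl group sits pseudo-equatorial; hydrolysis of the iminium releases aldehyde 11 and the catalyst, and NaBH4 then reduces the formyl groups in the same flask. The closest known reaction type is the proline-catalysed direct anti cross-aldol of aldehyde donors, alpha-oxygenated acetaldehydes included, with non-enolisable acceptors under slow donor addition. No ring is closed. C8 (the enamine carbon) and C7 (the acceptor carbonyl carbon) are both set by the (S)-configured catalyst, giving the anti (2S,3S) aldehyde, which is the erythro (7S,8R) arrangement once the formyl carbon becomes C9H2OH (only the descriptor of C8 changes, not its geometry). The step needs enantiofacial control, anti diastereoselectivity and cross- over homo-aldol selectivity: the first two come from the acid-directed enamine transition state, the third from an acceptor that cannot enolise, is activated by its para acyloxy group and is held in excess while the donor stays dilute. Immediate cold reduction removes the epimerisable, retro-aldol-prone aldehyde and leaves the vinylogous-ester carbonyl of the flavone and the pivalate untouched.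

Step 8
Reactants: 12 the dibenzyl-protected erythro diol
Product: 13 4-[(1S,2R)-2-[4-(5,7-dihydroxy-4-oxo-4H-chromen-2-yl)-2,6-dimethoxyphenoxy]-1,3-dihydroxypropyl]phenyl pivalate
Conditions: H2 (1 atm), 10% Pd/C, THF–EtOAc, rt, stopped after uptake of two equivalents
Reagents that add atoms: none
Why: Neutral heterogeneous hydrogenolysis cleaves the two aryl benzyl ethers, whereas the benzylic C7 carbinol, deactivated by the para pivaloyloxy group and the beta-oxygen, and the cross-conjugated C2–C3 double bond of the flavone react far more slowly.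

Step 9
Reactants: 13 the 5,7-dihydroxy pivalate
Product: 14 tricin 4'-O-[erythro-(7S,8R)-β-(4-hydroxyphenyl)glyceryl] ether (target)
Conditions: K2CO3, MeOH, rt; pH 7 phosphate buffer
Reagents that add atoms: none
Why: Base-catalysed methanolysis (transesterification) of the aryl ester, which has a phenoxide leaving group and cleaves at room temperature, under conditions and a neutral quench too mild for quinone-methide formation or acid-catalysed epimerisation at C7, so both stereocenters pass unchanged into the target.

Compound list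
1 | 2,4,6-trihydroxyacetophenone | CC(=O)c1c(O)cc(O)cc1O | starting material
2 | 4,6-bis(benzyloxy)-2-hydroxyacetophenone | CC(=O)c1c(O)cc(OCc2ccccc2)cc1OCc1ccccc1 | intermediate
3 | syringaldehyde | COc1cc(C=O)cc(OC)c1O | starting material
4 | bromoacetaldehyde diethyl acetal | CCOC(CBr)OCC | starting material
5 | 4-(2,2-diethoxyethoxy)-3,5-dimethoxybenzaldehyde | CCOC(COc1c(OC)cc(C=O)cc1OC)OCC | intermediate
6 | (E)-1-[2,4-bis(benzyloxy)-6-hydroxyphenyl]-3-[4-(2,2-diethoxyethoxy)-3,5-dimethoxyphenyl]prop-2-en-1-one | CCOC(COc1c(OC)cc(/C=C/C(=O)c2c(O)cc(OCc3ccccc3)cc2OCc2ccccc2)cc1OC)OCC | intermediate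
7 | 5,7-bis(benzyloxy)-2-[4-(2,2-diethoxyethoxy)-3,5-dimethoxyphenyl]-4H-chromen-4-one | CCOC(COc1c(OC)cc(-c2cc(=O)c3c(OCc4ccccc4)cc(OCc4ccccc4)cc3o2)cc1OC)OCC | intermediate
8 | {4-[5,7-bis(benzyloxy)-4-oxo-4H-chromen-2-yl]-2,6-dimethoxyphenoxy}acetaldehyde | O=CCOc1c(OC)cc(-c2cc(=O)c3c(OCc4ccccc4)cc(OCc4ccccc4)cc3o2)cc1OC | intermediate
9 | 4-hydroxybenzaldehyde | O=Cc1ccc(O)cc1 | starting material
10 | 4-formylphenyl pivalate | CC(C)(C)C(=O)Oc1ccc(C=O)cc1 | intermediate
11 | 4-[(1S,2S)-2-{4-[5,7-bis(benzyloxy)-4-oxo-4H-chromen-2-yl]-2,6-dimethoxyphenoxy}-1-hydroxy-3-oxopropyl]phenyl pivalate (anti aldol aldehyde, not isolated) | COc1cc(-c2cc(=O)c3c(OCc4ccccc4)cc(OCc4ccccc4)cc3o2)cc(OC)c1O[C@H](C=O)[C@@H](O)c1ccc(OC(=O)C(C)(C)C)cc1 | intermediate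
12 | 4-[(1S,2R)-2-{4-[5,7-bis(benzyloxy)-4-oxo-4H-chromen-2-yl]-2,6-dimethoxyphenoxy}-1,3-dihydroxypropyl]phenyl pivalate | COc1cc(-c2cc(=O)c3c(OCc4ccccc4)cc(OCc4ccccc4)cc3o2)cc(OC)c1O[C@H](CO)[C@@H](O)c1ccc(OC(=O)C(C)(C)C)cc1 | intermediate
13 | 4-[(1S,2R)-2-[4-(5,7-dihydroxy-4-oxo-4H-chromen-2-yl)-2,6-dimethoxyphenoxy]-1,3-dihydroxypropyl]phenyl pivalate | COc1cc(-c2cc(=O)c3c(O)cc(O)cc3o2)cc(OC)c1O[C@H](CO)[C@@H](O)c1ccc(OC(=O)C(C)(C)C)cc1 | intermediate
14 | 2-(4-{[(1S,2R)-1,3-dihydroxy-1-(4-hydroxyphenyl)propan-2-yl]oxy}-3,5-dimethoxyphenyl)-5,7-dihydroxy-4H-chromen-4-one | COc1cc(-c2cc(=O)c3c(O)cc(O)cc3o2)cc(OC)c1O[C@H](CO)[C@@H](O)c1ccc(O)cc1 | target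

Total step count: 9 (the aldol and its in-flask reduction count as one step).
Longest linear sequence: 7 steps (steps 1, 3, 4, 5, 7, 8, 9; the branch starting with step 2 is equally long).

Steps most likely to fail

1. Step 7. The aromatic acceptor may give poor anti/syn or facial selectivity. Enamine formation next to the bulky 2,6-dimethoxyaryloxy group may be slow. The donor may self-condense, or the adduct may undergo retro-aldol before reduction. The fallback is an auxiliary-controlled aldol at the carboxylic acid oxidation level, setting out from aldehyde 8. Pinnick oxidation (NaClO2, NaH2PO4, 2-methyl-2-butene, tBuOH–THF–H2O) gives {4-[5,7-bis(benzyloxy)-4-oxo-4H-chromen-2-yl]-2,6-dimethoxyphenoxy}acetic acid F1. Activation with pivaloyl chloride and Et3N, then acylation of (R)-4-benzyl-2-oxazolidinone in the presence of LiCl, gives the N-(aryloxyacetyl) imide F2. A MgCl2-catalysed anti-aldol of the imide (Et3N, Me3SiCl, EtOAc, rt) with aldehyde 10 gives the O-trimethylsilyl anti adduct F3. Dilute acid removes the silyl group to leave the anti hydroxy imide F4. NaBH4 in wet THF then cleaves the auxiliary reductively, and the sequence comes back to the route at diol 12. The (R)-auxiliary is the antipode that a chelated magnesium enolate is expected to steer to the (2S,3S) adduct. This sense, and the use of an aryloxyacetyl imide in this reaction, would be checked on a model first; the antipodal auxiliary would be taken if the other sense were found.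

2. Step 4. The HI and water formed in hot DMSO may hydrolyse the acetal and degrade the freed aldehyde, or the 5-benzyl ether may be lost. The fallback sets out from chalcone 6. NaOAc in refluxing EtOH closes ring C at the flavanone level to give racemic 5,7-bis(benzyloxy)-2-[4-(2,2-diethoxyethoxy)-3,5-dimethoxyphenyl]chroman-4-one F5. DDQ in refluxing dioxane then dehydrogenates C2–C3 by hydride abstraction, with no acid and no water formed. The sequence comes back to the route at flavone 7.

3. Step 8. Over-reduction may occur (hydrogenolysis of the benzylic C7–O bond or saturation of C2–C3), or a poorly soluble substrate may stall. The fallback moves debenzylation ahead of the aldol, where no benzylic carbinol is present, and sets out from flavone acetal 7. H2 over Pd/C in THF gives tricin 4'-O-(2,2-diethoxyethyl) ether F6. Aqueous HCl in THF frees tricin 4'-O-(2-oxoethyl) ether F7. The L-proline aldol with 10 in DMF, run as in step 7, gives the free-phenol anti aldol aldehyde F8, which is reduced in the same flask with NaBH4. The sequence comes back to the route at pivalate 13, leaving only step 9.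

Further compounds
F1 | step 7 | {4-[5,7-bis(benzyloxy)-4-oxo-4H-chromen-2-yl]-2,6-dimethoxyphenoxy}acetic acid | O=C(O)COc1c(OC)cc(-c2cc(=O)c3c(OCc4ccccc4)cc(OCc4ccccc4)cc3o2)cc1OC
F2 | step 7 | (R)-4-benzyl-3-({4-[5,7-bis(benzyloxy)-4-oxo-4H-chromen-2-yl]-2,6-dimethoxyphenoxy}acetyl)oxazolidin-2-one | O=C(COc1c(OC)cc(-c2cc(=O)c3c(OCc4ccccc4)cc(OCc4ccccc4)cc3o2)cc1OC)N1[C@H](Cc2ccccc2)COC1=O
F3 | step 7 | O-trimethylsilyl (2S,3S) anti aldol adduct of the (R)-4-benzyl-2-oxazolidinone imide | COc1cc(-c2cc(=O)c3c(OCc4ccccc4)cc(OCc4ccccc4)cc3o2)cc(OC)c1O[C@H](C(=O)N1[C@H](Cc2ccccc2)COC1=O)[C@@H](O[Si](C)(C)C)c1ccc(OC(=O)C(C)(C)C)cc1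
F4 | step 7 | (2S,3S) anti 2-aryloxy-3-hydroxy imide of (R)-4-benzyl-2-oxazolidinone | COc1cc(-c2cc(=O)c3c(OCc4ccccc4)cc(OCc4ccccc4)cc3o2)cc(OC)c1O[C@H](C(=O)N1[C@H](Cc2ccccc2)COC1=O)[C@@H](O)c1ccc(OC(=O)C(C)(C)C)cc1
F5 | step 4 | racemic 5,7-bis(benzyloxy)-2-[4-(2,2-diethoxyethoxy)-3,5-dimethoxyphenyl]chroman-4-one | CCOC(COc1c(OC)cc(C2CC(=O)c3c(OCc4ccccc4)cc(OCc4ccccc4)cc3O2)cc1OC)OCC
F6 | step 8 | tricin 4'-O-(2,2-diethoxyethyl) ether | CCOC(COc1c(OC)cc(-c2cc(=O)c3c(O)cc(O)cc3o2)cc1OC)OCC
F7 | step 8 | tricin 4'-O-(2-oxoethyl) ether | O=CCOc1c(OC)cc(-c2cc(=O)c3c(O)cc(O)cc3o2)cc1OC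
F8 | step 8 | 4-[(1S,2S)-2-[4-(5,7-dihydroxy-4-oxo-4H-chromen-2-yl)-2,6-dimethoxyphenoxy]-1-hydroxy-3-oxopropyl]phenyl pivalate | COc1cc(-c2cc(=O)c3c(O)cc(O)cc3o2)cc(OC)c1O[C@H](C=O)[C@@H](O)c1ccc(OC(=O)C(C)(C)C)cc1
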